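**Retrosynthetic overview**

1. Target 18 comes from chroman 17 by removal of two MOM ethers. Rings A and B are bought as benzene rings, and the pyran ring is the only ring formed, last, by O1–C2 Mitsunobu closure of phenol alcohol 16.
2. 16 comes from tertiary boronic ester 14, in which boron on C3 and silicon on C2 are temporary groups: the C3–B bond is protonated with retention and the C2–Si bond is oxidised to C2–OH.
3. 14 comes from one three-component, enantioselective conjunctive cross-coupling that forms C2–C3 and C4–C4a together from 1-(ring B)vinyl boronate 8, a silylmethyl magnesium reagent (C2) and ring A bromide 10.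
4. Enabling feature: C3 is a benzylic methine that carries ring B and sits between two methylenes, C2 (bound to O1) and C4 (bound to C4a of ring A). C3=C4 can therefore be a 1,1-disubstituted alkene with boron on C3, so that C4 accepts the ring A arylpalladium and C3 receives a C2 group that migrates from boron.
5. 8 comes from gallacetophenone: 4-O-prenylation, protection, aromatic Claisen rearrangement (1,1-dimethylallyl group at C5'), enol triflate formation and Miyaura borylation.

Key step: step 9

Remark: the SMILES is read as the (3S)-isoflavan. Chroman numbering (O1, C2, C3, C4, C4a, C8a) is used for the pyran-ring atoms. ArB stands for 2-methoxy-3,4-bis(methoxymethoxy)-5-(2-methylbut-3-en-2-yl)phenyl and TBS for tert-butyldimethylsilyl.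

Assumption: step 9 is written for the enantiomer of the ferrocenyl bisphosphine that gives (S)-14; the first run would show which one that is.

**Route**

Step 1
Reactants: 1 2,3,4-trihydroxyacetophenone (gallacetophenone)
Product: 2 1-[2,3-dihydroxy-4-(3-methylbut-2-enyloxy)phenyl]ethanone
Conditions: prenyl bromide (1.05 equiv), NaHCO3, DMF, 40 °C, N2
Reagents that add atoms: prenyl bromide (1-bromo-3-methylbut-2-ene), CC(C)=CCBr
Why: Williamson ether synthesis under a weak base, in which the 4-OH (para to the acetyl group and not held in the hydrogen bond that ties up the 2-OH) is the most acidic phenol and should be alkylated first.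

Step 2
Reactants: 2 1-[2,3-dihydroxy-4-(3-methylbut-2-enyloxy)phenyl]ethanone
Product: 3 1-[2-hydroxy-3-(methoxymethoxy)-4-(3-methylbut-2-enyloxy)phenyl]ethanone
Conditions: MOMCl (1.1 equiv), i-Pr2NEt, CH2Cl2, 0 °C
Reagents that add atoms: chloromethyl methyl ether, COCCl
Why: Chemoselective MOM ether formation, since the free 3-OH reacts with the amine-activated chloromethyl ether while the 2-OH stays locked in its hydrogen bond to the ketone.

Step 3
Reactants: 3 1-[2-hydroxy-3-(methoxymethoxy)-4-(3-methylbut-2-enyloxy)phenyl]ethanone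
Product: 4 1-[2-methoxy-3-(methoxymethoxy)-4-(3-methylbut-2-enyloxy)phenyl]ethanone
Conditions: MeI, K2CO3, DMF, 40 °C
Reagents that add atoms: iodomethane, CI
Why: Williamson methylation of the only remaining phenol, whose chelation is overcome by carbonate in a polar aprotic solvent.

Step 4
Reactants: 4 1-[2-methoxy-3-(methoxymethoxy)-4-(3-methylbut-2-enyloxy)phenyl]ethanone
Product: 5 1-[4-hydroxy-2-methoxy-3-(methoxymethoxy)-5-(2-methylbut-3-en-2-yl)phenyl]ethanone
Conditions: PhNEt2, 190 °C, sealed tube, argon, short reaction time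
Reagents that add atoms: none
Why: Aromatic Claisen rearrangement ([3,3]-sigmatropic shift with allyl inversion, then tautomerisation), in which only C5 of the two ortho positions bears hydrogen, so the 1,1-dimethylallyl group and the new 4-OH should arise there.

Step 5
Reactants: 5 1-[4-hydroxy-2-methoxy-3-(methoxymethoxy)-5-(2-methylbut-3-en-2-yl)phenyl]ethanone
Product: 6 1-[2-methoxy-3,4-bis(methoxymethoxy)-5-(2-methylbut-3-en-2-yl)phenyl]ethanone (ArB–COCH3)
Conditions: NaH (1.05 equiv), MOMCl, DMF, 0 °C
Reagents that add atoms: chloromethyl methyl ether, COCCl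
Why: MOM protection through the sodium phenoxide, which forms selectively because the hindered phenol is far more acidic than the methyl ketone.

Step 6
Reactants: 6 1-[2-methoxy-3,4-bis(methoxymethoxy)-5-(2-methylbut-3-en-2-yl)phenyl]ethanone
Product: 7 1-ArB-ethenyl trifluoromethanesulfonate
Conditions: KN(SiMe3)2, PhNTf2, THF, −78 °C
Reagents that add atoms: N-phenylbis(trifluoromethanesulfonimide), O=S(=O)(N(c1ccccc1)S(=O)(=O)C(F)(F)F)C(F)(F)F
Why: Enol triflate synthesis by deprotonation at the only enolisable position and O-sulfonylation of the potassium enolate.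

Step 7
Reactants: 7 1-ArB-ethenyl trifluoromethanesulfonate
Product: 8 2-(1-ArB-ethenyl)-4,4,5,5-tetramethyl-1,3,2-dioxaborolane
Conditions: B2pin2, PdCl2(PPh3)2 (3 mol %), PPh3, KOPh, toluene, 50 °C
Reagents that add atoms: bis(pinacolato)diboron, CC1(C)OB(OC1(C)C)B1OC(C)(C)C(C)(C)O1
Why: Miyaura borylation of a 1-alkenyl triflate (oxidative addition, phenoxide-assisted boron transfer, reductive elimination), which keeps the 1,1-disubstituted alkene in place.

Step 8
Reactants: 9 4-bromoresorcinol (4-bromobenzene-1,3-diol)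
Product: 10 1-bromo-2,4-bis(tert-butyldimethylsilyloxy)benzene
Conditions: TBSCl (2.2 equiv), imidazole, DMF, rt
Reagents that add atoms: tert-butyldimethylsilyl chloride, CC(C)(C)[Si](C)(C)Cl
Why: Standard imidazole-promoted silylation of both phenols, with bromine ortho to one silyloxy group and para to the other as C4a, C8a and C7 require.

Step 9
Reactants: 8 2-(1-ArB-ethenyl)-4,4,5,5-tetramethyl-1,3,2-dioxaborolane; 10 1-bromo-2,4-bis(tert-butyldimethylsilyloxy)benzene; 11 (chloromethyl)(isopropoxy)dimethylsilane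
Product: 14 2-[(2S)-1-[2,4-bis(tert-butyldimethylsilyloxy)phenyl]-2-ArB-3-[isopropoxy(dimethyl)silyl]propan-2-yl]-4,4,5,5-tetramethyl-1,3,2-dioxaborolane, via Grignard reagent 12 (not isolated), via boron ate complex 13 (not isolated)
Conditions: 11, Mg, THF, reflux; add to 8, THF, 0 °C to rt; then 10, NaOTf, Pd(OAc)2 (3 mol %), 1,1'-bis[bis(4-methoxy-3,5-dimethylphenyl)phosphino]-2,2'-bis[(dimethylamino)(phenyl)methyl]ferrocene (MandyPhos type, 3.6 mol %, enantiomer chosen for the configuration of 14), THF, 60 °C
Reagents that add atoms: none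
Why: Proposed new method: the magnesium reagent 12 adds to boron of 8 to give ate complex 13, zerovalent palladium bearing the chiral ferrocenyl bisphosphine inserts into the C–Br bond of 10, NaOTf removes the halide, and the cationic arylpalladium binds the alkene of 13 and triggers a 1,2-metalate shift in which the silylmethyl group moves from boron to C3 (C2–C3 bond) while C4 becomes bound to palladium, after which reductive elimination forms C4–C4a. The closest known reaction type is the palladium-catalysed enantioselective conjunctive cross-coupling of alkenyl boron ate complexes, which includes α-alkyl-substituted alkenyl boronates giving tertiary boronic esters and Grignard-derived ate complexes used with aryl bromides and NaOTf; new here are the α-aryl group on the alkenyl boronate and the α-silylmethyl migrating group. No ring is closed in this step, since the pyran ring is completed later through O1–C2. The new C3 stereocentre is controlled by the ligand, which decides the alkene face taken by palladium and therefore the opposite face on which the migrating group arrives. The step needs conjunctive coupling to win over direct Suzuki-type transfer and over β-hydride elimination: the chelating bisphosphine leaves no free site for transmetalation, the silylmethyl group is the only carbon group on boron that can migrate, and the fully substituted C3 leaves the C4–palladium intermediate without a β-hydrogen. Regiochemistry is fixed by boron, which makes C3 the migration terminus and the unsubstituted CH2 (C4) the site of arylation.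

Step 10
Reactants: 14 2-[(2S)-1-[2,4-bis(tert-butyldimethylsilyloxy)phenyl]-2-ArB-3-[isopropoxy(dimethyl)silyl]propan-2-yl]-4,4,5,5-tetramethyl-1,3,2-dioxaborolane
Product: 16 4-[(2S)-2-ArB-3-hydroxypropyl]benzene-1,3-diol, via fluorosilane 15 (not isolated)
Conditions: Bu4NF·3H2O (excess), toluene/THF, 45 °C; then KHCO3, KF, 30% H2O2, THF/MeOH, 40 °C
Reagents that add atoms: hydrogen peroxide, OO
Why: Fluoride forms the ate complex of the tertiary benzylic boronic ester, whose C–B bond is protonated by water with retention at C3 (stereospecific protodeboronation), while the same reagent removes both aryl silyl ethers and converts the alkoxysilane into a fluorosilane that buffered peroxide oxidises to the primary alcohol (Tamao–Fleming oxidation) without touching C3.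

Step 11
Reactants: 16 4-[(2S)-2-ArB-3-hydroxypropyl]benzene-1,3-diol
Product: 17 (3S)-3-ArB-3,4-dihydro-2H-chromen-7-ol
Conditions: PPh3, DIAD, THF (0.01 M), 0 °C to rt
Reagents that add atoms: none
Why: Mitsunobu etherification in which only the ortho phenol can reach the activated primary carbon in a six-membered closure, so O1–C2 should form intramolecularly at high dilution while C3 is not involved and keeps its configuration.

Step 12
Reactants: 17 (3S)-3-ArB-3,4-dihydro-2H-chromen-7-ol
Product: 18 4-[(3S)-7-hydroxy-3,4-dihydro-2H-chromen-3-yl]-3-methoxy-6-(2-methylbut-3-en-2-yl)benzene-1,2-diol (target)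
Conditions: HCl (2 M aq), MeOH, 40 °C, degassed
Reagents that add atoms: none
Why: Acid-catalysed acetal exchange with methanol should remove both MOM ethers under mild conditions that leave the terminal alkene, the aryl methyl ether and the C3 stereocentre untouched.

**Compound list**

1 | 2,3,4-trihydroxyacetophenone (gallacetophenone) | CC(=O)c1ccc(O)c(O)c1O | starting material
2 | 1-[2,3-dihydroxy-4-(3-methylbut-2-enyloxy)phenyl]ethanone | CC(=O)c1ccc(OCC=C(C)C)c(O)c1O | intermediate
3 | 1-[2-hydroxy-3-(methoxymethoxy)-4-(3-methylbut-2-enyloxy)phenyl]ethanone | CC(=O)c1ccc(OCC=C(C)C)c(OCOC)c1O | intermediate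
4 | 1-[2-methoxy-3-(methoxymethoxy)-4-(3-methylbut-2-enyloxy)phenyl]ethanone | CC(=O)c1ccc(OCC=C(C)C)c(OCOC)c1OC | intermediate
5 | 1-[4-hydroxy-2-methoxy-3-(methoxymethoxy)-5-(2-methylbut-3-en-2-yl)phenyl]ethanone | CC(=O)c1cc(C(C)(C)C=C)c(O)c(OCOC)c1OC | intermediate
6 | 1-[2-methoxy-3,4-bis(methoxymethoxy)-5-(2-methylbut-3-en-2-yl)phenyl]ethanone | CC(=O)c1cc(C(C)(C)C=C)c(OCOC)c(OCOC)c1OC | intermediate
7 | 1-[2-methoxy-3,4-bis(methoxymethoxy)-5-(2-methylbut-3-en-2-yl)phenyl]ethenyl trifluoromethanesulfonate | C=C(OS(=O)(=O)C(F)(F)F)c1cc(C(C)(C)C=C)c(OCOC)c(OCOC)c1OC | intermediate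
8 | 2-{1-[2-methoxy-3,4-bis(methoxymethoxy)-5-(2-methylbut-3-en-2-yl)phenyl]ethenyl}-4,4,5,5-tetramethyl-1,3,2-dioxaborolane | C=C(B1OC(C)(C)C(C)(C)O1)c1cc(C(C)(C)C=C)c(OCOC)c(OCOC)c1OC | intermediate
9 | 4-bromoresorcinol | Oc1ccc(Br)c(O)c1 | starting material
10 | 1-bromo-2,4-bis(tert-butyldimethylsilyloxy)benzene | CC(C)(C)[Si](C)(C)Oc1ccc(Br)c(O[Si](C)(C)C(C)(C)C)c1 | intermediate
11 | (chloromethyl)(isopropoxy)dimethylsilane | CC(C)O[Si](C)(C)CCl | starting material
12 | [(isopropoxydimethylsilyl)methyl]magnesium chloride (formed in the flask) | CC(C)O[Si](C)(C)C[Mg]Cl | intermediate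
13 | chloromagnesium [1-ArB-ethenyl][(isopropoxydimethylsilyl)methyl](pinacolato)borate (formed in the flask) | C=C(c1cc(C(C)(C)C=C)c(OCOC)c(OCOC)c1OC)[B-]1(C[Si](C)(C)OC(C)C)OC(C)(C)C(C)(C)O1.[Mg+]Cl | intermediate
14 | 2-[(2S)-1-[2,4-bis(tert-butyldimethylsilyloxy)phenyl]-2-ArB-3-[isopropoxy(dimethyl)silyl]propan-2-yl]-4,4,5,5-tetramethyl-1,3,2-dioxaborolane | C=CC(C)(C)c1cc([C@@](B2OC(C)(C)C(C)(C)O2)(C[Si](C)(C)OC(C)C)Cc2ccc(O[Si](C)(C)C(C)(C)C)cc2O[Si](C)(C)C(C)(C)C)c(OC)c(OCOC)c1OCOC | intermediate
15 | 4-[(2S)-2-ArB-3-[fluoro(dimethyl)silyl]propyl]benzene-1,3-diol (formed in the flask) | C=CC(C)(C)c1cc([C@@H](C[Si](C)(C)F)Cc2ccc(O)cc2O)c(OC)c(OCOC)c1OCOC | intermediate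
16 | 4-[(2S)-2-ArB-3-hydroxypropyl]benzene-1,3-diol | C=CC(C)(C)c1cc([C@@H](CO)Cc2ccc(O)cc2O)c(OC)c(OCOC)c1OCOC | intermediate
17 | (3S)-3-[2-methoxy-3,4-bis(methoxymethoxy)-5-(2-methylbut-3-en-2-yl)phenyl]-3,4-dihydro-2H-chromen-7-ol | C=CC(C)(C)c1cc([C@H]2COc3cc(O)ccc3C2)c(OC)c(OCOC)c1OCOC | intermediate
18 | 4-[(3S)-7-hydroxy-3,4-dihydro-2H-chromen-3-yl]-3-methoxy-6-(2-methylbut-3-en-2-yl)benzene-1,2-diol | C=CC(C)(C)c1cc([C@H]2COc3cc(O)ccc3C2)c(OC)c(O)c1O | target

**Step count and risks**

Total step count: 12. Longest linear sequence: 11 steps (steps 1 to 7, then 9 to 12).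

Steps most likely to fail:

1. Step 9 (proposed new method). The ate complex may form incompletely at the hindered boron, the alkenyl group may transfer directly to palladium, or facial selectivity may be poor with the ortho-substituted aryl group on the alkene. The fallback is lithiation–borylation, which is known chemistry; it sets out from 6 and 10 (and uses 12) and comes back at 14. Palladium-catalysed ketone α-arylation of 6 with 10 (Pd2(dba)3, Xantphos, K3PO4, toluene, 80 °C) should give 2-[2,4-bis(tert-butyldimethylsilyloxy)phenyl]-1-ArB-ethan-1-one F1. Noyori-type transfer hydrogenation (RuCl[(R,R)-TsNCH(Ph)CH(Ph)NH2](p-cymene), HCO2H/Et3N) should give the (R)-alcohol F2. Carbamoylation (i-Pr2NCOCl, Et3N, DMAP) gives the N,N-diisopropylcarbamate F3. In parallel, Grignard reagent 12 and 2-isopropoxy-4,4,5,5-tetramethyl-1,3,2-dioxaborolane give the silylmethyl boronic ester F4. Lithiation of F3 (s-BuLi, Et2O, −78 °C), borylation with F4 and 1,2-migration on warming with MgBr2·OEt2/MeOH would give 14 (retention in lithiation and borylation, inversion in the migration), and the route continues with step 10.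

2. Step 10. Protonolysis of the C–B bond at the crowded, electron-rich benzylic centre may be slow or lose configuration, and the free resorcinol may suffer oxidative damage during the silicon oxidation. The fallback sets C3 on a carbon that receives its hydrogen under catalyst control; it sets out from 14 and comes back at 16. Oxidation of the C–B bond (NaBO3·4H2O, THF/H2O) should give the β-hydroxysilane F5. Peterson elimination (KH, THF) should give the 1,1-disubstituted alkene F6. Copper-catalysed enantioselective hydroboration of this α-substituted styrene (enantiopure (NHC)CuCl, NaOt-Bu, B2pin2, MeOH, THF) should give the primary boronic ester F7 with C3 set by the catalyst. Oxidation (NaBO3·4H2O) gives the alcohol F8, and Bu4NF removes both silyl ethers to return 16.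

3. Step 4. At the temperature of the rearrangement the new ortho-(1,1-dimethylallyl)phenol may react further, by isomerisation of the side chain (abnormal Claisen pathway) or by addition of the phenol to the alkene. The fallback installs the group by cross-coupling; it sets out from 1 and comes back at 6. Bromination of 1 (NBS, MeCN, 0 °C) should occur at C5, ortho to the 4-OH and para to the 2-OH, to give 1-(5-bromo-2,3,4-trihydroxyphenyl)ethanone F9. MOMCl/i-Pr2NEt protects the 3- and 4-OH to give F10, and MeI/K2CO3 methylates the 2-OH to give the aryl bromide F11. A Suzuki–Miyaura coupling with 4,4,5,5-tetramethyl-2-(3-methylbut-2-en-1-yl)-1,3,2-dioxaborolane (Pd(OAc)2, a bulky biaryl dialkylphosphine chosen for branched coupling at the γ-carbon of the allyl boronate, K3PO4, THF/H2O, 40 °C) would give 6.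

Further compounds

F1 | step 9 | 2-[2,4-bis(tert-butyldimethylsilyloxy)phenyl]-1-[2-methoxy-3,4-bis(methoxymethoxy)-5-(2-methylbut-3-en-2-yl)phenyl]ethan-1-one | C=CC(C)(C)c1cc(C(=O)Cc2ccc(O[Si](C)(C)C(C)(C)C)cc2O[Si](C)(C)C(C)(C)C)c(OC)c(OCOC)c1OCOC
F2 | step 9 | (1R)-2-[2,4-bis(tert-butyldimethylsilyloxy)phenyl]-1-[2-methoxy-3,4-bis(methoxymethoxy)-5-(2-methylbut-3-en-2-yl)phenyl]ethan-1-ol | C=CC(C)(C)c1cc([C@H](O)Cc2ccc(O[Si](C)(C)C(C)(C)C)cc2O[Si](C)(C)C(C)(C)C)c(OC)c(OCOC)c1OCOC
F3 | step 9 | (1R)-2-[2,4-bis(tert-butyldimethylsilyloxy)phenyl]-1-[2-methoxy-3,4-bis(methoxymethoxy)-5-(2-methylbut-3-en-2-yl)phenyl]ethyl N,N-diisopropylcarbamate | C=CC(C)(C)c1cc([C@H](OC(=O)N(C(C)C)C(C)C)Cc2ccc(O[Si](C)(C)C(C)(C)C)cc2O[Si](C)(C)C(C)(C)C)c(OC)c(OCOC)c1OCOC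
F4 | step 9 | 2-{[isopropoxy(dimethyl)silyl]methyl}-4,4,5,5-tetramethyl-1,3,2-dioxaborolane | CC(C)O[Si](C)(C)CB1OC(C)(C)C(C)(C)O1
F5 | step 10 | (2R)-1-[2,4-bis(tert-butyldimethylsilyloxy)phenyl]-3-[isopropoxy(dimethyl)silyl]-2-[2-methoxy-3,4-bis(methoxymethoxy)-5-(2-methylbut-3-en-2-yl)phenyl]propan-2-ol | C=CC(C)(C)c1cc([C@@](O)(C[Si](C)(C)OC(C)C)Cc2ccc(O[Si](C)(C)C(C)(C)C)cc2O[Si](C)(C)C(C)(C)C)c(OC)c(OCOC)c1OCOC
F6 | step 10 | 1-{3-[2,4-bis(tert-butyldimethylsilyloxy)phenyl]prop-1-en-2-yl}-2-methoxy-3,4-bis(methoxymethoxy)-5-(2-methylbut-3-en-2-yl)benzene | C=C(Cc1ccc(O[Si](C)(C)C(C)(C)C)cc1O[Si](C)(C)C(C)(C)C)c1cc(C(C)(C)C=C)c(OCOC)c(OCOC)c1OC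
F7 | step 10 | 2-[(2S)-3-[2,4-bis(tert-butyldimethylsilyloxy)phenyl]-2-[2-methoxy-3,4-bis(methoxymethoxy)-5-(2-methylbut-3-en-2-yl)phenyl]propyl]-4,4,5,5-tetramethyl-1,3,2-dioxaborolane | C=CC(C)(C)c1cc([C@@H](CB3OC(C)(C)C(C)(C)O3)Cc2ccc(O[Si](C)(C)C(C)(C)C)cc2O[Si](C)(C)C(C)(C)C)c(OC)c(OCOC)c1OCOC
F8 | step 10 | (2S)-3-[2,4-bis(tert-butyldimethylsilyloxy)phenyl]-2-[2-methoxy-3,4-bis(methoxymethoxy)-5-(2-methylbut-3-en-2-yl)phenyl]propan-1-ol | C=CC(C)(C)c1cc([C@@H](CO)Cc2ccc(O[Si](C)(C)C(C)(C)C)cc2O[Si](C)(C)C(C)(C)C)c(OC)c(OCOC)c1OCOC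
F9 | step 4 | 1-(5-bromo-2,3,4-trihydroxyphenyl)ethanone | CC(=O)c1cc(Br)c(O)c(O)c1O
F10 | step 4 | 1-[5-bromo-2-hydroxy-3,4-bis(methoxymethoxy)phenyl]ethanone | CC(=O)c1cc(Br)c(OCOC)c(OCOC)c1O
F11 | step 4 | 1-[5-bromo-2-methoxy-3,4-bis(methoxymethoxy)phenyl]ethanone | CC(=O)c1cc(Br)c(OCOC)c(OCOC)c1OC
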